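**Retrosynthetic overview**

1. The target is read as an upper flavan-3-ol (rings A, B, C; 2R,3S,4S, all-trans) bonded through C4 to C6 of an intact (−)-epicatechin (rings D, E, F; 2R,3R). The last two events are global hydrogenolysis and, before it, hydroboration of a C3=C4 alkene (a 4-aryl-flav-3-ene), which sets C3 and C4 from C2 alone.
2. Key disconnection: ring C is cut at O1–C8a and at C3–C4. This gives a diarylmethyl sulfone (ring A with fluorine on C8a; C4 carrying ring D and PhSO2) and (R)-2-[4-(benzyloxy)phenyl]oxirane (O1, C2, C3 and ring B).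
3. Enabling feature: C4 is doubly benzylic, lying between C4a of ring A and C6 of ring D, so it can be a sulfone-stabilised carbanion. C8a is the ring A carbon ortho to C4a and can carry a fluoride. O1 and C3 are both bonded to C2, which is an epoxide whose opening at C3 releases O1 as an alkoxide.
4. The sulfone comes from a three-component Friedel–Crafts reaction of C8-brominated penta-O-benzylepicatechin (C6 is the only free position of ring D), 4-(benzyloxy)-2-fluorobenzaldehyde and PhSO2H. The epoxide comes from CBS reduction of a phenacyl bromide.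
5. Ring order: rings A, B, D, E and F are bought; ring C is the only ring made, and it is made in the key step.

Key step: step 7

Remark: flavan numbering is used for both units. The CIP label of C2 of the upper unit reads R in 9 and 10, S in 12 to 15, and R in 17 and 18 only because the rank of C3 changes; the spatial arrangement fixed in step 5 is never touched.

**Route**

Step 1
Reactants: 1 (−)-epicatechin
Product: 2 (2R,3R)-5,7-bis(benzyloxy)-2-[3,4-bis(benzyloxy)phenyl]chroman-3-ol
Conditions: BnBr (4.4 equiv), K2CO3, DMF, 0 °C → rt, N2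
Reagents that add atoms: benzyl bromide (BrCc1ccccc1)
Why: Williamson etherification with K2CO3 alkylates the four phenols and leaves the less acidic C3 alcohol free, and the mild base at room temperature should not epimerise C2.

Step 2
Reactants: 2 tetra-O-benzylepicatechin
Product: 3 (2R,3R)-3,5,7-tris(benzyloxy)-2-[3,4-bis(benzyloxy)phenyl]chromane
Conditions: NaH, BnBr, Bu4NI (cat.), DMF, 0 °C → rt
Reagents that add atoms: benzyl bromide (BrCc1ccccc1)
Why: Williamson etherification of the secondary alcohol through its sodium alkoxide; only the O–H bond reacts, so C3 keeps its configuration.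

Step 3
Reactants: 3 penta-O-benzylepicatechin
Product: 4 (2R,3R)-3,5,7-tris(benzyloxy)-2-[3,4-bis(benzyloxy)phenyl]-8-bromochromane
Conditions: NBS (1.05 equiv), CH2Cl2, −78 °C → rt
Reagents that add atoms: N-bromosuccinimide (BrN1C(=O)CCC1=O)
Why: Electrophilic aromatic bromination of the phloroglucinol-type ring D of O-benzylated flavan-3-ols goes to C8 rather than to C6, which blocks C8 so that the next step can only use C6.

Step 4
Reactants: 4 8-bromo-penta-O-benzylepicatechin, 5 4-(benzyloxy)-2-fluorobenzaldehyde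
Product: 7 (2R,3R)-3,5,7-tris(benzyloxy)-2-[3,4-bis(benzyloxy)phenyl]-8-bromo-6-{[4-(benzyloxy)-2-fluorophenyl](phenylsulfonyl)methyl}chromane (both epimers at the sulfonyl carbon), via diaryl carbinol 6 (not isolated)
Conditions: PhSO2H (3 equiv), TsOH·H2O (20 mol %), MgSO4, CH2Cl2, 0 °C → rt
Reagents that add atoms: benzenesulfinic acid (OS(=O)c1ccccc1)
Why: Brønsted-acid three-component Friedel–Crafts sulfonylalkylation, the reaction type used to make 3-(1-sulfonylalkyl)indoles and 2-(1-sulfonylalkyl)phenols: C6 adds to the protonated aldehyde, carbinol 6 ionises to a doubly stabilised diarylmethyl cation, and benzenesulfinate traps it at sulfur before a second arene can add; the new carbon forms as both epimers, which does not matter because step 7 planarises it.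

Step 5
Reactants: 8 2-bromo-1-[4-(benzyloxy)phenyl]ethan-1-one
Product: 9 (1R)-2-bromo-1-[4-(benzyloxy)phenyl]ethan-1-ol
Conditions: (R)-2-methyl-CBS-oxazaborolidine (10 mol %), BH3·SMe2, THF, 0 °C; MeOH, then aqueous work-up
Reagents that add atoms: none
Why: Corey–Bakshi–Shibata reduction, in which the oxazaborolidine–borane complex delivers hydride to one ketone face with the aryl group as the large substituent; for an α-bromo aryl ketone the (R)-catalyst should give the (R)-bromohydrin, and one recrystallisation can raise the enantiomeric purity.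

Step 6
Reactants: 9 (R)-bromohydrin
Product: 10 (2R)-2-[4-(benzyloxy)phenyl]oxirane
Conditions: NaOH (2 M aq), THF, 0 °C → rt
Reagents that add atoms: none
Why: Intramolecular Williamson (3-exo-tet) closure of the bromohydrin alkoxide; the stereocentre is not involved, so its configuration is retained.

Step 7
Reactants: 7 diarylmethyl sulfone (both epimers), 10 (R)-epoxide
Product: 13 (2S)-7-(benzyloxy)-2-[4-(benzyloxy)phenyl]-4-(phenylsulfonyl)-4-[(2R,3R)-3,5,7-tris(benzyloxy)-2-[3,4-bis(benzyloxy)phenyl]-8-bromochroman-6-yl]chromane (both C4 epimers), via sulfonyl carbanion potassium salt 11 (not isolated), via open-chain potassium alkoxide 12 (not isolated)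
Conditions: KN(SiMe3)2 (1.1 equiv), THF, −78 °C; 10 (1.2 equiv), DMPU, −78 → 25 °C; then 18-crown-6, 65 °C
Reagents that add atoms: none
Why: Proposed new method: an anion-relay (3+3) annulation in which KN(SiMe3)2 turns either epimer of 7 into the same planar diaryl(sulfonyl)methyl carbanion 11, this opens epoxide 10 by SN2 at its CH2 carbon (C3–C4 bond), and the C2 alkoxide 12 so released displaces fluoride from C8a of ring A by SNAr through a Meisenheimer adduct (O1–C8a bond). The closest known reaction types are the opening of terminal epoxides by α-sulfonyl carbanions and the alkoxide-on-fluoroarene closure of the pyran ring of O-benzylated flavans; what is not known is their union in one flask on a fully substituted, doubly benzylic carbanion. Ring C is closed by a six-membered (6-exo-trig type) attack of O1 on the trigonal C8a, after which fluoride leaves. No stereocentre needs control here: C2 comes unchanged from 10 because none of its bonds is broken, and the sulfonyl-bearing C4 forms as two epimers that step 8 flattens again, so the step is stereoconvergent with respect to 7. The selectivities needed are CH2 versus benzylic opening of the epoxide (secured by the bulky, soft carbanion and the absence of any Lewis acid), C–F versus C–Br substitution (only fluoride is an SNAr leaving group on these unactivated rings, so the C8 bromide of ring D survives) and cyclisation versus proton quench (C4 is quaternary after the alkylation, so no acidic C–H remains to protonate the alkoxide).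

Step 8
Reactants: 13 4-sulfonylflavan (both C4 epimers)
Product: 15 (2S)-7-(benzyloxy)-2-[4-(benzyloxy)phenyl]-4-[(2R,3R)-3,5,7-tris(benzyloxy)-2-[3,4-bis(benzyloxy)phenyl]-8-bromochroman-6-yl]-2H-chromene, via flavan-4-ylium benzenesulfinate 14 (not isolated)
Conditions: Sc(OTf)3 (10 mol %), 2,6-di-tert-butyl-4-methylpyridine (1.5 equiv), CH2Cl2, −20 → 0 °C, in the dark
Reagents that add atoms: none
Why: E1 loss of benzenesulfinate, in which the Lewis acid pulls the sulfinate from the fully substituted C4 (carbenium ion 14 is stabilised by O1 and the 7-benzyloxy group of ring A and by the trialkoxy ring D) and the hindered pyridine removes a C3 proton to give the conjugated C3=C4 alkene; both C4 epimers converge on one product and C2, which is not part of the cation, should keep its configuration.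

Step 9
Reactants: 15 4-aryl-flav-3-ene
Product: 17 (2R,3S,4S)-7-(benzyloxy)-2-[4-(benzyloxy)phenyl]-4-[(2R,3R)-3,5,7-tris(benzyloxy)-2-[3,4-bis(benzyloxy)phenyl]-8-bromochroman-6-yl]chroman-3-ol, via C3 alkylborane 16 (not isolated)
Conditions: BH3·THF (excess), THF, 0 °C → rt; then NaOH (aq), H2O2, 0 °C
Reagents that add atoms: hydrogen peroxide (OO)
Why: Hydroboration–oxidation (syn, anti-Markovnikov), in which boron adds to C3 and hydrogen to the diaryl-substituted C4 from the face opposite the C2 aryl group, as in the known hydroboration of flav-3-enes to 2,3-trans-flavan-3-ols; after oxidation with retention the C3 hydroxyl is trans to the C2 aryl (3S) and cis to the new C4–H, which places ring D trans to the hydroxyl (4S).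

Step 10
Reactants: 17 hepta-O-benzyl bromo dimer
Product: 18 (2R,3S,4S)-2-(4-hydroxyphenyl)-4-[(2R,3R)-2-(3,4-dihydroxyphenyl)-3,5,7-trihydroxychroman-6-yl]chromane-3,7-diol (target)
Conditions: H2 (1 atm), Pd(OH)2/C, NaHCO3, THF/MeOH/H2O, rt
Reagents that add atoms: none
Why: Palladium-catalysed hydrogenolysis cleaves the seven O-benzyl groups and the aryl C–Br bond in one operation (NaHCO3 takes up HBr), as in the deprotection of C8-brominated perbenzylated procyanidins, and leaves the five stereocentres and the C4–C6 bond untouched.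

**Compound list**

1 | (−)-epicatechin, (2R,3R)-2-(3,4-dihydroxyphenyl)chromane-3,5,7-triol | c1c(O)c2C[C@@H](O)[C@@H](c3ccc(O)c(O)c3)Oc2cc1O | starting material
2 | (2R,3R)-5,7-bis(benzyloxy)-2-[3,4-bis(benzyloxy)phenyl]chroman-3-ol | c1c(OCc2ccccc2)c2C[C@@H](O)[C@@H](c3ccc(OCc4ccccc4)c(OCc4ccccc4)c3)Oc2cc1OCc1ccccc1 | intermediate
3 | (2R,3R)-3,5,7-tris(benzyloxy)-2-[3,4-bis(benzyloxy)phenyl]chromane | c1c(OCc2ccccc2)c2C[C@@H](OCc3ccccc3)[C@@H](c3ccc(OCc4ccccc4)c(OCc4ccccc4)c3)Oc2cc1OCc1ccccc1 | intermediate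
4 | (2R,3R)-3,5,7-tris(benzyloxy)-2-[3,4-bis(benzyloxy)phenyl]-8-bromochromane | c1c(OCc2ccccc2)c2C[C@@H](OCc3ccccc3)[C@@H](c3ccc(OCc4ccccc4)c(OCc4ccccc4)c3)Oc2c(Br)c1OCc1ccccc1 | intermediate
5 | 4-(benzyloxy)-2-fluorobenzaldehyde | O=Cc1ccc(OCc2ccccc2)cc1F | starting material
6 | [4-(benzyloxy)-2-fluorophenyl][(2R,3R)-3,5,7-tris(benzyloxy)-2-[3,4-bis(benzyloxy)phenyl]-8-bromochroman-6-yl]methanol, both carbinol epimers | OC(c1ccc(OCc2ccccc2)cc1F)c1c(OCc2ccccc2)c2C[C@@H](OCc3ccccc3)[C@@H](c3ccc(OCc4ccccc4)c(OCc4ccccc4)c3)Oc2c(Br)c1OCc1ccccc1 | intermediate (not isolated)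
7 | (2R,3R)-3,5,7-tris(benzyloxy)-2-[3,4-bis(benzyloxy)phenyl]-8-bromo-6-{[4-(benzyloxy)-2-fluorophenyl](phenylsulfonyl)methyl}chromane, both epimers at the sulfonyl carbon | O=S(=O)(c1ccccc1)C(c1ccc(OCc2ccccc2)cc1F)c1c(OCc2ccccc2)c2C[C@@H](OCc3ccccc3)[C@@H](c3ccc(OCc4ccccc4)c(OCc4ccccc4)c3)Oc2c(Br)c1OCc1ccccc1 | intermediate
8 | 2-bromo-1-[4-(benzyloxy)phenyl]ethan-1-one | O=C(CBr)c1ccc(OCc2ccccc2)cc1 | starting material
9 | (1R)-2-bromo-1-[4-(benzyloxy)phenyl]ethan-1-ol | O[C@@H](CBr)c1ccc(OCc2ccccc2)cc1 | intermediate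
10 | (2R)-2-[4-(benzyloxy)phenyl]oxirane | O1C[C@H]1c1ccc(OCc2ccccc2)cc1 | intermediate
11 | potassium salt of the carbanion of 7 (carbanion at the sulfonyl carbon, the future C4) | [K+].O=S(=O)(c1ccccc1)[C-](c1ccc(OCc2ccccc2)cc1F)c1c(OCc2ccccc2)c2C[C@@H](OCc3ccccc3)[C@@H](c3ccc(OCc4ccccc4)c(OCc4ccccc4)c3)Oc2c(Br)c1OCc1ccccc1 | intermediate (not isolated)
12 | potassium (1S)-1-[4-(benzyloxy)phenyl]-3-[4-(benzyloxy)-2-fluorophenyl]-3-(phenylsulfonyl)-3-[(2R,3R)-3,5,7-tris(benzyloxy)-2-[3,4-bis(benzyloxy)phenyl]-8-bromochroman-6-yl]propan-1-olate, both epimers at the sulfonyl carbon | [K+].[O-][C@@H](CC(S(=O)(=O)c1ccccc1)(c1ccc(OCc2ccccc2)cc1F)c1c(OCc2ccccc2)c2C[C@@H](OCc3ccccc3)[C@@H](c3ccc(OCc4ccccc4)c(OCc4ccccc4)c3)Oc2c(Br)c1OCc1ccccc1)c1ccc(OCc2ccccc2)cc1 | intermediate (not isolated)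
13 | (2S)-7-(benzyloxy)-2-[4-(benzyloxy)phenyl]-4-(phenylsulfonyl)-4-[(2R,3R)-3,5,7-tris(benzyloxy)-2-[3,4-bis(benzyloxy)phenyl]-8-bromochroman-6-yl]chromane, both C4 epimers | [C@@H]1(c2ccc(OCc3ccccc3)cc2)CC(S(=O)(=O)c2ccccc2)(c2c(OCc3ccccc3)c3C[C@@H](OCc4ccccc4)[C@@H](c4ccc(OCc5ccccc5)c(OCc5ccccc5)c4)Oc3c(Br)c2OCc2ccccc2)c2ccc(OCc3ccccc3)cc2O1 | intermediate
14 | (2S)-7-(benzyloxy)-2-[4-(benzyloxy)phenyl]-4-[(2R,3R)-3,5,7-tris(benzyloxy)-2-[3,4-bis(benzyloxy)phenyl]-8-bromochroman-6-yl]chroman-4-ylium benzenesulfinate | [O-]S(=O)c1ccccc1.[C@@H]1(c2ccc(OCc3ccccc3)cc2)C[C+](c2c(OCc3ccccc3)c3C[C@@H](OCc4ccccc4)[C@@H](c4ccc(OCc5ccccc5)c(OCc5ccccc5)c4)Oc3c(Br)c2OCc2ccccc2)c2ccc(OCc3ccccc3)cc2O1 | intermediate (not isolated)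
15 | (2S)-7-(benzyloxy)-2-[4-(benzyloxy)phenyl]-4-[(2R,3R)-3,5,7-tris(benzyloxy)-2-[3,4-bis(benzyloxy)phenyl]-8-bromochroman-6-yl]-2H-chromene | [C@@H]1(c2ccc(OCc3ccccc3)cc2)C=C(c2c(OCc3ccccc3)c3C[C@@H](OCc4ccccc4)[C@@H](c4ccc(OCc5ccccc5)c(OCc5ccccc5)c4)Oc3c(Br)c2OCc2ccccc2)c2ccc(OCc3ccccc3)cc2O1 | intermediate
16 | C3 alkylborane of 17 (BH2 in place of the C3 hydroxyl, same configuration) | C(c1ccccc1)Oc1ccc([C@H]2Oc3cc(OCc4ccccc4)ccc3[C@@H](c3c(OCc5ccccc5)c(Br)c4c(c3OCc3ccccc3)C[C@@H](OCc3ccccc3)[C@@H](c3ccc(OCc5ccccc5)c(OCc5ccccc5)c3)O4)[C@@H]2B)cc1 | intermediate (not isolated)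
17 | (2R,3S,4S)-7-(benzyloxy)-2-[4-(benzyloxy)phenyl]-4-[(2R,3R)-3,5,7-tris(benzyloxy)-2-[3,4-bis(benzyloxy)phenyl]-8-bromochroman-6-yl]chroman-3-ol | C(c1ccccc1)Oc1ccc([C@H]2Oc3cc(OCc4ccccc4)ccc3[C@@H](c3c(OCc5ccccc5)c(Br)c4c(c3OCc3ccccc3)C[C@@H](OCc3ccccc3)[C@@H](c3ccc(OCc5ccccc5)c(OCc5ccccc5)c3)O4)[C@@H]2O)cc1 | intermediate
18 | (2R,3S,4S)-2-(4-hydroxyphenyl)-4-[(2R,3R)-2-(3,4-dihydroxyphenyl)-3,5,7-trihydroxychroman-6-yl]chromane-3,7-diol | Oc1ccc([C@H]2Oc3cc(O)ccc3[C@@H](c3c(O)cc4c(c3O)C[C@@H](O)[C@@H](c3ccc(O)c(O)c3)O4)[C@@H]2O)cc1 | target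

**Step count and risks**

Total step count: 10. Longest linear sequence: 8 steps (steps 1, 2, 3, 4, 7, 8, 9, 10); steps 5 and 6 form the short second branch.

Steps most likely to fail:

1. Step 7 (Proposed new method).
   - What may go wrong: the fully substituted carbanion may open the epoxide too slowly or at the benzylic carbon, and alkoxide 12 may undergo Grob-type fragmentation or lose sulfinate before the slow SNAr closes ring C.
   - Fallback (known chemistry; sets out from 5 and 10, comes back at 17; ring D is attached last): 5 would be converted with propane-1,3-dithiol and BF3·OEt2 into 2-[4-(benzyloxy)-2-fluorophenyl]-1,3-dithiane F1. Its 2-lithio derivative (n-BuLi, THF, −78 → −30 °C) should open 10 at CH2 to give (1S)-1-[4-(benzyloxy)phenyl]-2-{2-[4-(benzyloxy)-2-fluorophenyl]-1,3-dithian-2-yl}ethan-1-ol F2. KH and 18-crown-6 in DMF would close ring C by SNAr to (2S)-7-(benzyloxy)-2-[4-(benzyloxy)phenyl]spiro[chromane-4,2'-[1,3]dithiane] F3. MeI and CaCO3 in aqueous MeCN would unmask (2S)-7-(benzyloxy)-2-[4-(benzyloxy)phenyl]chroman-4-one F4. NaBH4 would give (2S)-7-(benzyloxy)-2-[4-(benzyloxy)phenyl]chroman-4-ol F5, and catalytic TsOH in toluene would dehydrate it to (2S)-7-(benzyloxy)-2-[4-(benzyloxy)phenyl]-2H-chromene F6. OsO4 with N-methylmorpholine N-oxide should dihydroxylate anti to the C2 aryl group to give (2R,3S,4S)-7-(benzyloxy)-2-[4-(benzyloxy)phenyl]chromane-3,4-diol F7. BF3·OEt2-promoted ionisation of the C4 hydroxyl of F7 in the presence of 4 would then form the C4–C6 bond trans to the C3 hydroxyl (the classical flavan-3,4-diol route to 4-arylflavan-3-ols, with C8 of the nucleophile blocked by bromine) and give 17.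

2. Step 4.
   - What may go wrong: Friedel–Crafts attack at the hindered C6 may be slow, and the sulfone may re-ionise under the acid so that the cation is drained into over-arylation or decomposition while the sulfinic acid disproportionates.
   - Fallback (sets out from 4, comes back at 7): Vilsmeier–Haack formylation (POCl3, DMF) at C6 would give (2R,3R)-3,5,7-tris(benzyloxy)-2-[3,4-bis(benzyloxy)phenyl]-8-bromochromane-6-carbaldehyde F8. Addition of 4-(benzyloxy)-2-fluorophenyllithium (from purchased 4-(benzyloxy)-1-bromo-2-fluorobenzene and n-BuLi, THF, −78 °C) would give carbinol 6, here isolated. Acid-mediated substitution of its hydroxyl by PhSO2H would give 7.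

3. Step 10.
   - What may go wrong: hydrogenolysis may stall through catalyst poisoning by bromide, leaving partly benzylated material, or may over-reduce by opening the benzylic C2–O1 bonds of rings C and F.
   - Fallback (sets out from 17, comes back at 18): radical debromination with Bu3SnH and azobisisobutyronitrile in toluene at 80 °C would give (2R,3S,4S)-7-(benzyloxy)-2-[4-(benzyloxy)phenyl]-4-[(2R,3R)-3,5,7-tris(benzyloxy)-2-[3,4-bis(benzyloxy)phenyl]chroman-6-yl]chroman-3-ol F9. The seven benzyl ethers would then be removed without hydrogen by BCl3 and pentamethylbenzene in CH2Cl2 at −78 °C to give 18.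

**Further compounds**

F1 | step 7 | 2-[4-(benzyloxy)-2-fluorophenyl]-1,3-dithiane | Fc1cc(OCc2ccccc2)ccc1C1SCCCS1
F2 | step 7 | (1S)-1-[4-(benzyloxy)phenyl]-2-{2-[4-(benzyloxy)-2-fluorophenyl]-1,3-dithian-2-yl}ethan-1-ol | O[C@@H](CC1(SCCCS1)c1ccc(OCc2ccccc2)cc1F)c1ccc(OCc2ccccc2)cc1
F3 | step 7 | (2S)-7-(benzyloxy)-2-[4-(benzyloxy)phenyl]spiro[chromane-4,2'-[1,3]dithiane] | [C@@H]1(c2ccc(OCc3ccccc3)cc2)CC2(SCCCS2)c2ccc(OCc3ccccc3)cc2O1
F4 | step 7 | (2S)-7-(benzyloxy)-2-[4-(benzyloxy)phenyl]chroman-4-one | [C@@H]1(c2ccc(OCc3ccccc3)cc2)CC(=O)c2ccc(OCc3ccccc3)cc2O1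
F5 | step 7 | (2S)-7-(benzyloxy)-2-[4-(benzyloxy)phenyl]chroman-4-ol (C4 epimers, mainly 2,4-cis) | [C@@H]1(c2ccc(OCc3ccccc3)cc2)CC(O)c2ccc(OCc3ccccc3)cc2O1
F6 | step 7 | (2S)-7-(benzyloxy)-2-[4-(benzyloxy)phenyl]-2H-chromene | [C@@H]1(c2ccc(OCc3ccccc3)cc2)C=Cc2ccc(OCc3ccccc3)cc2O1
F7 | step 7 | (2R,3S,4S)-7-(benzyloxy)-2-[4-(benzyloxy)phenyl]chromane-3,4-diol | C(c1ccccc1)Oc1ccc([C@H]2Oc3cc(OCc4ccccc4)ccc3[C@H](O)[C@@H]2O)cc1
F8 | step 4 | (2R,3R)-3,5,7-tris(benzyloxy)-2-[3,4-bis(benzyloxy)phenyl]-8-bromochromane-6-carbaldehyde | O=Cc1c(OCc2ccccc2)c2C[C@@H](OCc3ccccc3)[C@@H](c3ccc(OCc4ccccc4)c(OCc4ccccc4)c3)Oc2c(Br)c1OCc1ccccc1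
F9 | step 10 | (2R,3S,4S)-7-(benzyloxy)-2-[4-(benzyloxy)phenyl]-4-[(2R,3R)-3,5,7-tris(benzyloxy)-2-[3,4-bis(benzyloxy)phenyl]chroman-6-yl]chroman-3-ol | C(c1ccccc1)Oc1ccc([C@H]2Oc3cc(OCc4ccccc4)ccc3[C@@H](c3c(OCc5ccccc5)cc4c(c3OCc3ccccc3)C[C@@H](OCc3ccccc3)[C@@H](c3ccc(OCc5ccccc5)c(OCc5ccccc5)c3)O4)[C@@H]2O)cc1
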